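**Pl

**Plan**

1. Retrosynthesis: the two benzyl ethers come off last. Ring B (the tetramethylcyclohexanetrione) is then cut at two C–C bonds: the bond from its side-chain-bearing carbon to one flanking carbonyl, and the bond from the other flanking carbonyl to its CMe2 neighbour. This gives a (4R)-4-isobutyl-3,4-dihydrocoumarin and methyl 2,2,4-trimethyl-3-oxopentanoate.
2. Enabling feature: ring B is a C(=O)–CMe2–C(=O)–CMe2 chain (two dimethylketene units, already joined in the keto ester) closed by a CH–C(=O) unit. That unit is C3–C2 of the dihydrocoumarin, whose O1–C2 aryl ester bond activates C2 for acyl transfer and whose C4 carries the isobutyl group, the stereocentre and ring A.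
3. Further back: the C4–H bond (hydride addition to the coumarin), the benzyl ethers, the ring A–acyl bond and the two bonds of a Pechmann condensation lead to 2-methylphloroglucinol, ethyl 5-methyl-3-oxohexanoate and 3-phenylpropanoyl chloride.
4. Forward order: ring A is bought; the lactone ring is fused on (step 1), acylated and benzylated (steps 2 and 3) and reduced (step 4); ring B is annulated onto the lactone carbonyl while the lactone opens (step 6); hydrogenolysis ends the route (step 7). Step 5 supplies the keto ester.
5. Stereochemistry: the only stereocentre is set in step 4 by ligand-controlled copper hydride addition to C4 (4R) and is not touched afterwards. Its descriptor becomes S in the ring B compounds only because the CIP priorities change.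

Key step: step 6

Assumption on step 1: the lactone is taken to close through the hydroxyl next to the methyl group (8-methyl coumarin 3). If the 6-methyl isomer forms instead, the same operations lead through the 6-methyl-8-acyl lactone to the same target, because ring A carries OH on three alternate carbons and methyl, acyl and side chain on the other three.

Assumption on step 4: the (S) ligand is written as the working choice. The sense of induction on a 4-alkyl-5-alkoxycoumarin cannot be predicted with confidence, and the enantiomeric ligand is used if the first run shows the 4S lactone.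

**Route**

Step 1
Reactants: 1 2-methylbenzene-1,3,5-triol (2,4,6-trihydroxytoluene); 2 ethyl 5-methyl-3-oxohexanoate
Product: 3 5,7-dihydroxy-8-methyl-4-(2-methylpropyl)-2H-chromen-2-one
Conditions: conc. H2SO4, 0 °C → rt; pour onto ice
Reagents that add atoms: none
Why: Pechmann condensation, in which the protonated ketone of 2 alkylates a free ring carbon of the very electron-rich phenol 1 and the neighbouring hydroxyl lactonises with loss of water and ethanol, as is routine for phloroglucinols and β-keto esters.

Step 2
Reactants: 3 5,7-dihydroxy-8-methyl-4-(2-methylpropyl)-2H-chromen-2-one; 4 3-phenylpropanoyl chloride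
Product: 5 5,7-dihydroxy-8-methyl-4-(2-methylpropyl)-6-(3-phenylpropanoyl)-2H-chromen-2-one
Conditions: 4 (2 equiv), AlCl3 (4 equiv), PhNO2/ClCH2CH2Cl, 70 °C; then ice/1 M HCl
Reagents that add atoms: none
Why: Friedel–Crafts C-acylation (direct, or by O-acylation and Fries shift under the same conditions) at C6, the only free ring position and ortho to both hydroxyls, a reaction well known for 5,7-dihydroxy-4-alkylcoumarins with AlCl3; the resorcinol-type ring carbon is far more nucleophilic than the phenyl ring of 4, so closure of the acylium ion to 1-indanone should stay a minor drain that the excess of 4 covers.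

Step 3
Reactants: 5 5,7-dihydroxy-8-methyl-4-(2-methylpropyl)-6-(3-phenylpropanoyl)-2H-chromen-2-one
Product: 6 5,7-bis(benzyloxy)-8-methyl-4-(2-methylpropyl)-6-(3-phenylpropanoyl)-2H-chromen-2-one
Conditions: BnBr (3 equiv), K2CO3 (4 equiv), Bu4NI (cat.), DMF, 60 °C
Reagents that add atoms: benzyl bromide, BrCc1ccccc1
Why: Double Williamson etherification, in which carbonate in a dipolar aprotic solvent favours O- over C-alkylation of the fully substituted ring and warming is expected to overcome the hydrogen bonding of both hydroxyls to the ketone, while the lactone is stable to dry K2CO3.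

Step 4
Reactants: 6 5,7-bis(benzyloxy)-8-methyl-4-(2-methylpropyl)-6-(3-phenylpropanoyl)-2H-chromen-2-one
Product: 7 (4R)-5,7-bis(benzyloxy)-8-methyl-4-(2-methylpropyl)-6-(3-phenylpropanoyl)-3,4-dihydro-2H-chromen-2-one
Conditions: Cu(OAc)2·H2O (5 mol %), (S)-DTBM-SEGPHOS (5.5 mol %), (EtO)2MeSiH (1.3 equiv), t-BuOH (1.5 equiv), toluene, 0 °C → rt
Reagents that add atoms: none
Why: Copper hydride asymmetric conjugate reduction of a β,β-disubstituted unsaturated lactone, known for coumarins, in which the bisphosphine-bound CuH delivers hydride to one face of C4 and so sets the 4R centre, tert-butanol protonates the copper enolate at C3 and the silane regenerates CuH; the ketone, twisted between two ortho benzyloxy groups, and the saturated lactone should react more slowly when the silane is kept near one equivalent.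

Step 5
Reactants: 8 2,2,4,4-tetramethylcyclobutane-1,3-dione
Product: 9 methyl 2,2,4-trimethyl-3-oxopentanoate
Conditions: NaOMe (5 mol %), MeOH, 0 °C → rt; AcOH quench
Reagents that add atoms: methanol, CO
Why: Base-catalysed alcoholysis of dimethylketene dimer, in which methoxide adds to a carbonyl of the strained dione and retro-Claisen ring opening releases the ketone enolate, protonated by methanol; it should stop at the keto ester because relief of ring strain makes the first cleavage far faster than a second.

Step 6
Reactants: 7 (4R)-5,7-bis(benzyloxy)-8-methyl-4-(2-methylpropyl)-6-(3-phenylpropanoyl)-3,4-dihydro-2H-chromen-2-one; 9 methyl 2,2,4-trimethyl-3-oxopentanoate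
Product: 12 2-[(1S)-1-[2,4-bis(benzyloxy)-6-hydroxy-5-methyl-3-(3-phenylpropanoyl)phenyl]-3-methylbutyl]-3-hydroxy-4,4,6,6-tetramethylcyclohex-2-ene-1,5-dione, via lithium enolate 10 (not isolated), via ring-opened dioxo ester 11 (not isolated)
Conditions: 9 (3.0 equiv), LiN(iPr)2 (2.9 equiv), THF, −78 °C, 30 min; 7 in THF, −78 → −20 °C; LiN(SiMe3)2 (3.0 equiv), −20 °C → rt; cold 1 M HCl
Reagents that add atoms: none
Why: LiN(iPr)2 removes the one enolisable proton of 9, and the tetrasubstituted lithium enolate 10 attacks through carbon the lactone carbonyl of 7 (an aryl ester locked in the reactive lactone geometry); the adduct collapses with loss of the ring A phenoxide to give 11, and if 10 instead deprotonates C3 the ketene–phenoxide formed by E1cB opening is trapped by 10 at carbon and reaches the enolate of 11 directly. LiN(SiMe3)2 then enolises the only CH2 beside the new ketone, and this carbon attacks the methyl ester in a 6-(enolendo)-exo-trig Dieckmann closure of ring B, helped by the two gem-dimethyl groups; the trione is deprotonated at once to its delocalised enolate, which pulls both equilibria forward and protects the product from retro-Claisen and retro-Michael cleavage. The closest known reactions are the Claisen acylation of α,α-disubstituted ketone enolates by aryl esters and lactones and the Dieckmann cyclisation of 2,2,4,4-tetramethyl-3,5-dioxo esters to syncarpic acid type triones; only their combination in one flask on this substrate is untried. No stereocentre is formed: C4 of 7 is not acidic under these conditions and becomes, unchanged in space, the S-configured benzylic carbon of 12. The step needs C- over O-acylation, favoured by the lithium counter-ion in THF without polar additives and self-correcting because an enol ester formed at oxygen is itself an acyl donor towards 10, and it needs ring closure from the lactone-derived CH2 and not from the enolate of the aryl ketone, which forms reversibly with the excess base but can reach no carbonyl through a ring of fewer than eight atoms and is reprotonated on work-up. Amide bases are used throughout because a stoichiometric alkoxide would cleave the non-enolisable 1,3-diketone of 11.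

Step 7
Reactants: 12 2-[(1S)-1-[2,4-bis(benzyloxy)-6-hydroxy-5-methyl-3-(3-phenylpropanoyl)phenyl]-3-methylbutyl]-3-hydroxy-4,4,6,6-tetramethylcyclohex-2-ene-1,5-dione
Product: 13 3-hydroxy-4,4,6,6-tetramethyl-2-[(1S)-3-methyl-1-[2,4,6-trihydroxy-3-methyl-5-(3-phenylpropanoyl)phenyl]butyl]cyclohex-2-ene-1,5-dione
Conditions: H2 (1 atm), Pd/C (10 wt %), EtOAc, rt
Reagents that add atoms: none
Why: Hydrogenolysis of the two aryl benzyl ethers under neutral conditions, under which the hydrogen-bonded acylphloroglucinol ketone and the tetrasubstituted enol double bond of ring B are not expected to be reduced and no acid is present that could cyclodehydrate a phenol onto the trione.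

**Compound list**

1 | 2-methylbenzene-1,3,5-triol (2,4,6-trihydroxytoluene) | Cc1c(O)cc(O)cc1O | starting material
2 | ethyl 5-methyl-3-oxohexanoate | CCOC(=O)CC(=O)CC(C)C | starting material
3 | 5,7-dihydroxy-8-methyl-4-(2-methylpropyl)-2H-chromen-2-one | O=C1C=C(CC(C)C)c2c(O)cc(O)c(C)c2O1 | intermediate
4 | 3-phenylpropanoyl chloride | O=C(Cl)CCc1ccccc1 | starting material
5 | 5,7-dihydroxy-8-methyl-4-(2-methylpropyl)-6-(3-phenylpropanoyl)-2H-chromen-2-one | O=C1C=C(CC(C)C)c2c(O)c(C(=O)CCc3ccccc3)c(O)c(C)c2O1 | intermediate
6 | 5,7-bis(benzyloxy)-8-methyl-4-(2-methylpropyl)-6-(3-phenylpropanoyl)-2H-chromen-2-one | O=C1C=C(CC(C)C)c2c(OCc3ccccc3)c(C(=O)CCc3ccccc3)c(OCc3ccccc3)c(C)c2O1 | intermediate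
7 | (4R)-5,7-bis(benzyloxy)-8-methyl-4-(2-methylpropyl)-6-(3-phenylpropanoyl)-3,4-dihydro-2H-chromen-2-one | O=C1C[C@@H](CC(C)C)c2c(OCc3ccccc3)c(C(=O)CCc3ccccc3)c(OCc3ccccc3)c(C)c2O1 | intermediate
8 | 2,2,4,4-tetramethylcyclobutane-1,3-dione | CC1(C)C(=O)C(C)(C)C1=O | starting material
9 | methyl 2,2,4-trimethyl-3-oxopentanoate | COC(=O)C(C)(C)C(=O)C(C)C | intermediate
10 | lithium 1-methoxy-2,2,4-trimethyl-1-oxopent-3-en-3-olate | [Li+].COC(=O)C(C)(C)C([O-])=C(C)C | intermediate (not isolated)
11 | methyl (7R)-7-[2,4-bis(benzyloxy)-6-hydroxy-5-methyl-3-(3-phenylpropanoyl)phenyl]-2,2,4,4,9-pentamethyl-3,5-dioxodecanoate (formed as its lithium phenoxide) | COC(=O)C(C)(C)C(=O)C(C)(C)C(=O)C[C@@H](CC(C)C)c1c(OCc2ccccc2)c(C(=O)CCc2ccccc2)c(OCc2ccccc2)c(C)c1O | intermediate (not isolated)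
12 | 2-[(1S)-1-[2,4-bis(benzyloxy)-6-hydroxy-5-methyl-3-(3-phenylpropanoyl)phenyl]-3-methylbutyl]-3-hydroxy-4,4,6,6-tetramethylcyclohex-2-ene-1,5-dione | Cc1c(OCc2ccccc2)c(C(=O)CCc2ccccc2)c(OCc2ccccc2)c([C@H](CC(C)C)C2=C(O)C(C)(C)C(=O)C(C)(C)C2=O)c1O | intermediate
13 | 3-hydroxy-4,4,6,6-tetramethyl-2-[(1S)-3-methyl-1-[2,4,6-trihydroxy-3-methyl-5-(3-phenylpropanoyl)phenyl]butyl]cyclohex-2-ene-1,5-dione | Cc1c(O)c(C(=O)CCc2ccccc2)c(O)c([C@H](CC(C)C)C2=C(O)C(C)(C)C(=O)C(C)(C)C2=O)c1O | target

**Step count and risks**

Total steps: 7. Longest linear sequence: 6 (steps 1, 2, 3, 4, 6, 7); step 5 is a one-step side branch.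

Step 6 is the most likely to fail. Proton transfer from C3 of the lactone or from the aryl ketone to the hindered enolate may outpace carbonyl addition and lead to self-condensation of the lactone. Acylation may stop at oxygen. The methoxide released in the ring closure may cleave the 1,3-diketone of the open intermediate before it cyclises. The fallback separates the two bond formations and replaces the lactone by an acid chloride, a standard acyl donor for tetrasubstituted lithium enolates. It sets out from 7. The lactone is opened with aqueous NaOH, and phenoxide and carboxylate are both benzylated (BnBr, K2CO3, DMF) to benzyl (3R)-5-methyl-3-[2,4,6-tris(benzyloxy)-3-methyl-5-(3-phenylpropanoyl)phenyl]hexanoate F1. LiOH hydrolysis gives (3R)-5-methyl-3-[2,4,6-tris(benzyloxy)-3-methyl-5-(3-phenylpropanoyl)phenyl]hexanoic acid F2. Oxalyl chloride with catalytic DMF gives (3R)-5-methyl-3-[2,4,6-tris(benzyloxy)-3-methyl-5-(3-phenylpropanoyl)phenyl]hexanoyl chloride F3. This is added at −78 °C to lithium enolate 10 and gives, after isolation, methyl (7R)-2,2,4,4,9-pentamethyl-3,5-dioxo-7-[2,4,6-tris(benzyloxy)-3-methyl-5-(3-phenylpropanoyl)phenyl]decanoate F4. LiN(SiMe3)2 in THF then closes ring B in the same Dieckmann mode to 3-hydroxy-4,4,6,6-tetramethyl-2-[(1S)-3-methyl-1-[2,4,6-tris(benzyloxy)-3-methyl-5-(3-phenylpropanoyl)phenyl]butyl]cyclohex-2-ene-1,5-dione F5. Hydrogenolysis of its three benzyl ethers (H2, Pd/C) comes back to the route at 13.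

Step 4 is the second risk. Copper hydride may hydrosilylate the aryl ketone or over-reduce the saturated lactone to the lactol. Hydride delivery to the crowded, electron-rich C4 next to the 5-benzyloxy group may also be slow or poorly face-selective. The fallback sets the stereocentre by carboxylate-directed asymmetric hydrogenation, which leaves ketones and benzyl ethers alone. It sets out from 6. Aqueous NaOH opens the coumarin to disodium (2Z)-3-[2,4-bis(benzyloxy)-5-methyl-6-oxido-3-(3-phenylpropanoyl)phenyl]-5-methylhex-2-enoate F6. This is hydrogenated with Ru(OAc)2(BINAP) under hydrogen pressure in methanol (ligand enantiomer chosen by trial for the 3R acid) to (3R)-3-[2,4-bis(benzyloxy)-6-hydroxy-5-methyl-3-(3-phenylpropanoyl)phenyl]-5-methylhexanoic acid F7. Acidification relactonises it and returns to the route at 7.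

Step 2 is the third risk. The acyl chloride may be consumed by intramolecular acylation of its own phenyl ring. Acylation may stop at oxygen without Fries shift. Conversion at the position between the two hydroxyls may remain incomplete. The fallback uses a nitrile electrophile, which can neither cyclise to an indanone under these conditions nor acylate oxygen irreversibly. It sets out from 3. A Houben–Hoesch reaction with 3-phenylpropanenitrile (ZnCl2, HCl gas, Et2O) gives 1-[5,7-dihydroxy-8-methyl-4-(2-methylpropyl)-2-oxo-2H-chromen-6-yl]-3-phenylpropan-1-iminium chloride F8. Hydrolysis in hot water returns to the route at 5.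

**Further compounds**

F1 | step 6 | benzyl (3R)-5-methyl-3-[2,4,6-tris(benzyloxy)-3-methyl-5-(3-phenylpropanoyl)phenyl]hexanoate | O=C(OCc1ccccc1)C[C@@H](CC(C)C)c1c(OCc2ccccc2)c(C(=O)CCc2ccccc2)c(OCc2ccccc2)c(C)c1OCc1ccccc1
F2 | step 6 | (3R)-5-methyl-3-[2,4,6-tris(benzyloxy)-3-methyl-5-(3-phenylpropanoyl)phenyl]hexanoic acid | OC(=O)C[C@@H](CC(C)C)c1c(OCc2ccccc2)c(C(=O)CCc2ccccc2)c(OCc2ccccc2)c(C)c1OCc1ccccc1
F3 | step 6 | (3R)-5-methyl-3-[2,4,6-tris(benzyloxy)-3-methyl-5-(3-phenylpropanoyl)phenyl]hexanoyl chloride | ClC(=O)C[C@@H](CC(C)C)c1c(OCc2ccccc2)c(C(=O)CCc2ccccc2)c(OCc2ccccc2)c(C)c1OCc1ccccc1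
F4 | step 6 | methyl (7R)-2,2,4,4,9-pentamethyl-3,5-dioxo-7-[2,4,6-tris(benzyloxy)-3-methyl-5-(3-phenylpropanoyl)phenyl]decanoate | COC(=O)C(C)(C)C(=O)C(C)(C)C(=O)C[C@@H](CC(C)C)c1c(OCc2ccccc2)c(C(=O)CCc2ccccc2)c(OCc2ccccc2)c(C)c1OCc1ccccc1
F5 | step 6 | 3-hydroxy-4,4,6,6-tetramethyl-2-[(1S)-3-methyl-1-[2,4,6-tris(benzyloxy)-3-methyl-5-(3-phenylpropanoyl)phenyl]butyl]cyclohex-2-ene-1,5-dione | Cc1c(OCc2ccccc2)c(C(=O)CCc2ccccc2)c(OCc2ccccc2)c([C@H](CC(C)C)C2=C(O)C(C)(C)C(=O)C(C)(C)C2=O)c1OCc1ccccc1
F6 | step 4 | disodium (2Z)-3-[2,4-bis(benzyloxy)-5-methyl-6-oxido-3-(3-phenylpropanoyl)phenyl]-5-methylhex-2-enoate | [Na+].[Na+].[O-]C(=O)/C=C(/CC(C)C)c1c(OCc2ccccc2)c(C(=O)CCc2ccccc2)c(OCc2ccccc2)c(C)c1[O-]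
F7 | step 4 | (3R)-3-[2,4-bis(benzyloxy)-6-hydroxy-5-methyl-3-(3-phenylpropanoyl)phenyl]-5-methylhexanoic acid | OC(=O)C[C@@H](CC(C)C)c1c(OCc2ccccc2)c(C(=O)CCc2ccccc2)c(OCc2ccccc2)c(C)c1O
F8 | step 2 | 1-[5,7-dihydroxy-8-methyl-4-(2-methylpropyl)-2-oxo-2H-chromen-6-yl]-3-phenylpropan-1-iminium chloride | [Cl-].[NH2+]=C(CCc1ccccc1)c1c(O)c(C)c2OC(=O)C=C(CC(C)C)c2c1O
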